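**Retrosynthetic overview**
1. Target 14 ⇐ acetate 13; the C14/C15 bromochloride comes from the last trisubstituted olefin of 10 (Shi epoxide → bromide opening with inversion → bromonium opened by chloride).
2. Oxygen bridge C7–O–C10 (ring B, formed second) ⇐ trans-1,4-diol 8, by transannular displacement at C10 by the C7 hydroxyl with inversion.
3. Cyclohexane (ring A, C6–C11 bond, formed first) ⇐ acyclic epoxy-triene 7, by epoxide-triggered cation–olefin cyclisation with hydration of the C7 cation.
4. 7 ⇐ epoxy alcohol 4 + prenyl Grignard 5 (C12–C13 bond); 4 ⇐ (3S,6E)-nerolidyl acetate by C12 allylic oxidation and Sharpless epoxidation (sets C10 and C11).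
5. C3 is taken from natural (3S)-nerolidol 1.

Assumption 1: the presumed biosynthesis is taken to be an electrophile-triggered (bromonium or epoxide across C10–C11) C6→C11 cyclisation of (S)-geranyllinalool, hydration of the C7 cation, and bridge closure by displacement at C10 with inversion; locants follow geranyllinalool numbering (C1=C2 vinyl, C3 carbinol, ring carbons C6–C11, halogens on C14/C15).
Assumption 2: natural dextrorotatory (3S,6E)-nerolidol (cabreuva-oil grade) is commercially available in high enantiomeric purity.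

Direct capture of the C7 cation by the epoxide-derived C10 oxygen would give the C7,C10-bis-epimer of the target ring system (bridge syn to the C11 methyl). The route therefore brings the bridge oxygen in as water at C7 and inverts C10.

**Route**

Step 1
Reactants: 1 (3S,6E)-nerolidol
Product: 2 (3S,6E)-nerolidyl acetate
Conditions: Ac2O, Et3N, DMAP (cat.), CH2Cl2, rt
Reagents that add atoms: acetic anhydride, CC(=O)OC(C)=O
Why: DMAP-catalysed acylation (Steglich-type) esterifies the tertiary allylic hydroxyl without breaking the C3–O bond, so the 3S centre of the starting material is carried through and this oxygen can neither trap the C7 cation in step 5 nor be chlorinated in step 9.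

Step 2
Reactants: 2 (3S,6E)-nerolidyl acetate
Product: 3 (3S,6E,10E)-12-hydroxynerolidyl acetate
Conditions: SeO2 (0.3 equiv), t-BuOOH, salicylic acid (cat.), CH2Cl2, rt
Reagents that add atoms: tert-butyl hydroperoxide (oxygen source, relayed by catalytic SeO2), CC(C)(C)OO
Why: Sharpless–Umbreit SeO2 allylic oxidation (ene reaction then [2,3]-sigmatropic shift) hydroxylates the (E)-methyl of the terminal isopropylidene group in preference to the internal olefin, giving the (10E)-allylic alcohol that will direct the epoxidation; no stereocentre is formed.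

Step 3
Reactants: 3 (3S,6E,10E)-12-hydroxynerolidyl acetate
Product: 4 (3S,6E,10S,11S)-10,11-epoxy-12-hydroxy-10,11-dihydronerolidyl acetate
Conditions: Ti(OiPr)4 (10 mol %), L-(+)-diethyl tartrate (12 mol %), t-BuOOH, 4 Å molecular sieves, CH2Cl2, −20 °C
Reagents that add atoms: tert-butyl hydroperoxide, CC(C)(C)OO
Why: Sharpless asymmetric epoxidation oxidises only the olefin of the primary allylic alcohol, and the L-(+)-tartrate ligand sets C10 and C11 both as S (trans epoxide from the E-olefin).

Step 4
Reactants: 4 (3S,6E,10S,11S)-10,11-epoxy-12-hydroxy-10,11-dihydronerolidyl acetate; 5 3-methylbut-2-enylmagnesium chloride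
Product: 7 (3S,6E,10S,11S)-10,11-epoxy-10,11-dihydrogeranyllinalyl acetate, via epoxy triflate 6 (not isolated)
Conditions: Tf2O, 2,6-lutidine, CH2Cl2, −78 °C; then 5 (3 equiv), CuI (20 mol %), THF, −78 to −30 °C
Reagents that add atoms: none
Why: Copper-catalysed sp3–sp3 coupling (Kochi/Kotsuki-type) of the primary glycidyl-type triflate with the allylic Grignard reagent at its unsubstituted terminus forms C12–C13 at low temperature without opening the trisubstituted epoxide or attacking the hindered acetate, and no stereocentre is touched.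

Step 5
Reactants: 7 (3S,6E,10S,11S)-10,11-epoxy-10,11-dihydrogeranyllinalyl acetate
Product: 8 monocyclic trans-7,10-diol acetate (3S,6S,7S,10S,11S)
Conditions: (CF3)2CHOH, H2O (10 equiv), Ph4PBF4 (10 mol %), 0 °C to rt
Reagents that add atoms: water, O
Why: Epoxide-initiated cation–olefin cyclisation (Stork–Eschenmoser chair, promoted by the fluoroalcohol) in which the (6E)-olefin attacks C11 anti to the epoxide oxygen (inversion at C11, C10–O kept), the E geometry places the C5 chain equatorial (C6 S), and water captures the C7 cation on the equatorial side anti to the axial C11 methyl (C7 S), giving the trans-1,4-diol with the epoxide playing the part of the biosynthetic bromonium ion.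

Step 6
Reactants: 8 monocyclic trans-7,10-diol acetate (3S,6S,7S,10S,11S)
Product: 10 oxabicyclic acetate (3S,6S,7S,10R,11S), via C10 triflate 9 (not isolated)
Conditions: Tf2O (1.05 equiv), 2,6-lutidine, CH2Cl2, −78 °C to rt
Reagents that add atoms: none
Why: Selective triflation of the secondary C10 hydroxyl followed by transannular Williamson-type SN2 displacement by the trans-disposed tertiary C7 hydroxyl through a boat conformer closes the 7-oxabicyclo[2.2.1]heptane with inversion at C10 (S to R), the laboratory counterpart of biosynthetic displacement of a C10 leaving group.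

Step 7
Reactants: 10 oxabicyclic acetate (3S,6S,7S,10R,11S)
Product: 11 (14R)-14,15-epoxide of 10
Conditions: Shi ketone (D-fructose-derived, 30 mol %), KHSO5, K2CO3, Bu4NHSO4 (cat.), MeCN/CH2(OMe)2/H2O, 0 °C
Reagents that add atoms: potassium peroxymonosulfate, [K+].[O-]S(=O)(=O)OO
Why: Shi asymmetric epoxidation (chiral dioxirane, spiro transition state) oxidises the only remaining electron-rich trisubstituted olefin while the monosubstituted vinyl group is inert, and the D-fructose-derived ketone sets C14 as R.

Step 8
Reactants: 11 (14R)-14,15-epoxide of 10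
Product: 12 (14S)-14-bromo-15-hydroxy acetate (bromohydrin)
Conditions: Li2NiBr4, THF, 0 °C to rt
Reagents that add atoms: dilithium tetrabromonickelate, [Li+].[Li+].[Ni+2].[Br-].[Br-].[Br-].[Br-]
Why: Regioselective SN2 opening of the trisubstituted epoxide by soft bromide at the less substituted C14 proceeds with inversion (14R epoxide to 14S bromide) and leaves the tertiary C15 alcohol.

Step 9
Reactants: 12 (14S)-14-bromo-15-hydroxy acetate (bromohydrin)
Product: 13 (14S)-14-bromo-15-chloro acetate
Conditions: Me2C=C(Cl)NMe2 (Ghosez reagent), CH2Cl2, 0 °C to rt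
Reagents that add atoms: 1-chloro-N,N,2-trimethylprop-1-en-1-amine, CC(C)=C(Cl)N(C)C
Why: Neutral dehydroxychlorination with the Ghosez α-chloroenamine in which the activated tertiary C15–O ionises with anchimeric assistance from the neighbouring bromine (bromonium ion) and chloride opens it at the tertiary carbon, so the C14–Br bond is never broken, C14 stays S, and the Br/Cl placement mirrors biosynthetic bromonium–chloride capture.

Step 10
Reactants: 13 (14S)-14-bromo-15-chloro acetate
Product: 14 target CNP0297543.1 (3S,6S,7S,10R,11S,14S)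
Conditions: iBu2AlH, CH2Cl2, −78 °C
Reagents that add atoms: none
Why: Reductive ester cleavage with iBu2AlH at −78 °C frees the tertiary allylic alcohol without base, so the secondary bromide and tertiary chloride undergo neither elimination nor substitution and all six stereocentres are retained.

**Compound list**
1 | (3S,6E)-nerolidol, (3S,6E)-3,7,11-trimethyldodeca-1,6,10-trien-3-ol | C=C[C@@](C)(O)CC/C=C(\C)CCC=C(C)C | starting material
2 | (3S,6E)-3,7,11-trimethyldodeca-1,6,10-trien-3-yl acetate | C=C[C@@](C)(OC(C)=O)CC/C=C(\C)CCC=C(C)C | intermediate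
3 | (3S,6E,10E)-12-hydroxy-3,7,11-trimethyldodeca-1,6,10-trien-3-yl acetate | C=C[C@@](C)(OC(C)=O)CC/C=C(\C)CC/C=C(\C)CO | intermediate
4 | (3S,6E,10S,11S)-10,11-epoxy-12-hydroxy-3,7,11-trimethyldodeca-1,6-dien-3-yl acetate | C=C[C@@](C)(OC(C)=O)CC/C=C(\C)CC[C@@H]1O[C@@]1(C)CO | intermediate
5 | 3-methylbut-2-enylmagnesium chloride (prenylmagnesium chloride, commercial THF solution) | CC(C)=CC[Mg]Cl | starting material
6 | C12 trifluoromethanesulfonate of 4 (3S,6E,10S,11S) | C=C[C@@](C)(OC(C)=O)CC/C=C(\C)CC[C@@H]1O[C@@]1(C)COS(=O)(=O)C(F)(F)F | intermediate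
7 | (3S,6E,10S,11S)-10,11-epoxy-3,7,11,15-tetramethylhexadeca-1,6,14-trien-3-yl acetate | C=C[C@@](C)(OC(C)=O)CC/C=C(\C)CC[C@@H]1O[C@@]1(C)CCC=C(C)C | intermediate
8 | (3S)-5-[(1S,2S,3S,6S)-3,6-dihydroxy-2,6-dimethyl-2-(4-methylpent-3-en-1-yl)cyclohexyl]-3-methylpent-1-en-3-yl acetate (trans-1,4-diol, both hydroxyls equatorial) | C=C[C@@](C)(OC(C)=O)CC[C@@H]1[C@@](C)(O)CC[C@H](O)[C@@]1(C)CCC=C(C)C | intermediate
9 | secondary (ring C3, chain C10) trifluoromethanesulfonate of 8 | C=C[C@@](C)(OC(C)=O)CC[C@@H]1[C@@](C)(O)CC[C@H](OS(=O)(=O)C(F)(F)F)[C@@]1(C)CCC=C(C)C | intermediate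
10 | (3S)-5-[(1S,2S,3S,4R)-1,3-dimethyl-3-(4-methylpent-3-en-1-yl)-7-oxabicyclo[2.2.1]heptan-2-yl]-3-methylpent-1-en-3-yl acetate | C=C[C@@](C)(OC(C)=O)CC[C@H]1[C@](C)(CCC=C(C)C)[C@H]2CC[C@]1(C)O2 | intermediate
11 | (3S)-5-[(1S,2S,3S,4R)-3-{2-[(2R)-3,3-dimethyloxiran-2-yl]ethyl}-1,3-dimethyl-7-oxabicyclo[2.2.1]heptan-2-yl]-3-methylpent-1-en-3-yl acetate | C=C[C@@](C)(OC(C)=O)CC[C@H]1[C@](C)(CC[C@H]3OC3(C)C)[C@H]2CC[C@]1(C)O2 | intermediate
12 | (3S)-5-[(1S,2S,3S,4R)-3-[(3S)-3-bromo-4-hydroxy-4-methylpentyl]-1,3-dimethyl-7-oxabicyclo[2.2.1]heptan-2-yl]-3-methylpent-1-en-3-yl acetate | C=C[C@@](C)(OC(C)=O)CC[C@H]1[C@](C)(CC[C@H](Br)C(C)(C)O)[C@H]2CC[C@]1(C)O2 | intermediate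
13 | (3S)-5-[(1S,2S,3S,4R)-3-[(3S)-3-bromo-4-chloro-4-methylpentyl]-1,3-dimethyl-7-oxabicyclo[2.2.1]heptan-2-yl]-3-methylpent-1-en-3-yl acetate | C=C[C@@](C)(OC(C)=O)CC[C@H]1[C@](C)(CC[C@H](Br)C(C)(C)Cl)[C@H]2CC[C@]1(C)O2 | intermediate
14 | (3S)-5-[(1S,2S,3S,4R)-3-[(3S)-3-bromo-4-chloro-4-methylpentyl]-1,3-dimethyl-7-oxabicyclo[2.2.1]heptan-2-yl]-3-methylpent-1-en-3-ol (CNP0297543.1) | C=C[C@@](C)(O)CC[C@H]1[C@](C)(CC[C@H](Br)C(C)(C)Cl)[C@H]2CC[C@]1(C)O2 | target

**Step count and risk**
Total step count: 10. Longest linear sequence: 10 steps (1 → 14); compound 5 is purchased.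

The three steps most likely to fail are steps 5, 6 and 4.

The cyclisation with hydration (step 5) is the most exposed. The C7 cation can lose a proton or be captured by the C10 hydroxyl instead of water, and some epoxide may simply hydrolyse. The fallback sets out from 7 and replaces steps 5 and 6 together. MeAlCl2 in CH2Cl2 at −78 °C gives the classical proton-loss product, the exocyclic alkene alcohol F2 (with its endocyclic isomer, which converges later). Dess–Martin periodinane then gives the ketone F3. LiBH(sec-Bu)3 attacks from the equatorial side to give the axial alcohol F4, epimeric at C10. Intramolecular alkoxymercuration with Hg(OCOCF3)2 followed by NaBH4 closes the bridge from the retained C10 oxygen and comes back to the route at 10.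

The transannular etherification (step 6) requires SN2 attack at a secondary carbon next to a quaternary centre, where elimination or a 1,2-shift of the triflate could compete. The fallback sets out from 8. Dess–Martin periodinane oxidises only the secondary hydroxyl to the hydroxy ketone F5. LiBH(sec-Bu)3 gives the cis-diol F6 (C10 epimer of 8). Catalytic camphorsulfonic acid in CH2Cl2/(CF3)2CHOH ionises the tertiary C7 hydroxyl so that the C10 oxygen closes the bridge with retention at C10, the C–O bond now being made at C7. This comes back to the route at 10.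

The prenyl coupling (step 4) may give some attack through the substituted terminus of the Grignard reagent (reverse-prenyl product). The fallback sets out from 4 through the same triflate 6. CH2=CHCH2MgBr with CuI, which has no regiochemical ambiguity, gives the allyl epoxide F1. Cross-metathesis with 2-methylbut-2-ene using the second-generation Grubbs catalyst then installs the isopropylidene terminus and comes back to the route at 7.

**Further compounds**
F1 | step 4 | allyl epoxide, (3S,6E,10S,11S)-10,11-epoxy-3,7,11-trimethylpentadeca-1,6,14-trien-3-yl acetate | C=C[C@@](C)(OC(C)=O)CC/C=C(\C)CC[C@@H]1O[C@@]1(C)CCC=C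
F2 | step 5 | exocyclic alkene alcohol (C7=CH2; C6, C10 and C11 configured as in 8) | C=C[C@@](C)(OC(C)=O)CC[C@@H]1C(=C)CC[C@H](O)[C@@]1(C)CCC=C(C)C
F3 | step 5 | ketone (C10 carbonyl, C7=CH2) | C=C[C@@](C)(OC(C)=O)CC[C@@H]1C(=C)CCC(=O)[C@@]1(C)CCC=C(C)C
F4 | step 5 | axial alcohol (C10 epimer of F2) | C=C[C@@](C)(OC(C)=O)CC[C@@H]1C(=C)CC[C@@H](O)[C@@]1(C)CCC=C(C)C
F5 | step 6 | hydroxy ketone (C10 carbonyl, C7 hydroxyl as in 8) | C=C[C@@](C)(OC(C)=O)CC[C@@H]1[C@@](C)(O)CCC(=O)[C@@]1(C)CCC=C(C)C
F6 | step 6 | cis-diol (C10 epimer of 8) | C=C[C@@](C)(OC(C)=O)CC[C@@H]1[C@@](C)(O)CC[C@@H](O)[C@@]1(C)CCC=C(C)C
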